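**Retrosynthetic overview**

- The target is a depside: ring A (3-formyl-2-hydroxy-4-methoxy-6-methylbenzoyl) is esterified to O-5' of ring B (3'-formyl-2',4'-dihydroxy-6'-methylbenzoic acid). The plan rests on ring A: C1–C2–C3 with the ester carbonyl are the four carbons of an acetoacetate of the ring B phenol, and C4(OMe)–C5–C6(CH3) is an acetylketene dimethyl acetal.
- Last disconnections: the three benzyl groups (hydrogenolysis), then both formyl C–C bonds (C3–CHO and C3'–CHO) in one double Rieche formylation.
- Key disconnection: C3–C4 and C1–C6 of ring A, by TiCl4-mediated [3+3] cyclocondensation of the 1,3-bis(silyloxy)diene of the aryl acetoacetate with 4,4-dimethoxybut-3-en-2-one.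
- The acetoacetate comes from the ring B phenol and a dioxinone. The O–C5' bond comes from an Elbs oxidation of benzyl orsellinate, whose sulfate masks O-5' while O-2' and O-4' are benzylated.
- Ring order: ring B is bought as orsellinic acid; ring A is the only ring formed, and it is built on the ester oxygen of ring B.

Key step: step 8

Assumption: each ring is numbered as a benzoate (C1 bears the carboxyl carbon, ring B locants primed in the depsides). The enol ether and ketene acetal double bonds of 9, 10 and 14 are drawn as single isomers; their geometry is lost in ring A, so isomer mixtures would serve equally.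

**Route**

Step 1
Reactants: 1 orsellinic acid (2,4-dihydroxy-6-methylbenzoic acid)
Product: 2 benzyl 2,4-dihydroxy-6-methylbenzoate (benzyl orsellinate)
Conditions: BnBr (1.05 equiv), KHCO3 (1.1 equiv), DMF, 20 °C
Reagents that add atoms: benzyl bromide, BrCc1ccccc1
Why: Carboxylate SN2 alkylation; hydrogencarbonate deprotonates only the carboxylic acid, so both phenols stay free, and the low temperature avoids decarboxylation.

Step 2
Reactants: 2 benzyl 2,4-dihydroxy-6-methylbenzoate
Product: 3 potassium salt of benzyl 2,4-dihydroxy-6-methyl-5-(sulfonatooxy)benzoate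
Conditions: K2S2O8 (1.1 equiv), 2 M aq KOH, pyridine, 0 → 20 °C; H2SO4 to pH 5; Et2O wash (returns unreacted 2); n-BuOH extraction
Reagents that add atoms: potassium peroxodisulfate, [K+].[K+].[O-]S(=O)(=O)OOS(=O)(=O)[O-]
Why: Elbs persulfate oxidation; the phenolate attacks the peroxide oxygen through the carbon para to O-2, and C5 is the only open para position (C1, para to O-4, is blocked), so the new oxygen arrives at C5 already masked as a sulfate monoester, while the hindered ester of the phenolate dianion resists cold alkali.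

Step 3
Reactants: 3 potassium salt of benzyl 2,4-dihydroxy-6-methyl-5-(sulfonatooxy)benzoate
Product: 5 benzyl 2,4-bis(benzyloxy)-5-hydroxy-6-methylbenzoate, via dibenzylated aryl sulfate salt 4 (not isolated)
Conditions: BnBr (2.5 equiv), K2CO3 (3 equiv), DMF, 60 °C; filter, concentrate; then 2 M HCl, 1,4-dioxane, 60 °C
Reagents that add atoms: benzyl bromide, BrCc1ccccc1
Why: Williamson etherification of the two phenols, the sulfate monoester anion being too poor a nucleophile to be alkylated, followed by acid-catalysed hydrolysis of the aryl sulfate with S–O cleavage, the classical route from an Elbs sulfate to a selectively free quinol oxygen.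

Step 4
Reactants: 5 benzyl 2,4-bis(benzyloxy)-5-hydroxy-6-methylbenzoate; 6 2,2,6-trimethyl-4H-1,3-dioxin-4-one
Product: 8 benzyl 2,4-bis(benzyloxy)-6-methyl-5-(3-oxobutanoyloxy)benzoate, via acetylketene 7 (not isolated)
Conditions: 6 (1.5 equiv), toluene, 110 °C, acetone distilled off
Reagents that add atoms: none
Why: Acetoacetylation by acylketene trapping; retro-hetero-Diels–Alder fragmentation of the dioxinone releases acetylketene, which is small and reactive enough to acylate the doubly ortho-substituted phenol under neutral conditions.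

Step 5
Reactants: 8 benzyl 2,4-bis(benzyloxy)-6-methyl-5-(3-oxobutanoyloxy)benzoate
Product: 9 benzyl 2,4-bis(benzyloxy)-6-methyl-5-{[(2E)-3-(trimethylsilyloxy)but-2-enoyl]oxy}benzoate
Conditions: Me3SiCl (1.6 equiv), Et3N (1.8 equiv), toluene, 20 °C; filtered under argon, concentrated, used crude
Reagents that add atoms: chlorotrimethylsilane, C[Si](C)(C)Cl
Why: Soft enolisation and O-silylation of the ketone of a β-keto ester, the standard first stage of 1,3-bis(silyl enol ether) synthesis, in which no strong base meets the aryl ester.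

Step 6
Reactants: 9 benzyl 2,4-bis(benzyloxy)-6-methyl-5-{[(2E)-3-(trimethylsilyloxy)but-2-enoyl]oxy}benzoate
Product: 10 benzyl 2,4-bis(benzyloxy)-5-{[(1E)-1,3-bis(trimethylsilyloxy)buta-1,3-dien-1-yl]oxy}-6-methylbenzoate
Conditions: LiN(iPr)2 (LDA, 1.2 equiv), Me3SiCl (1.5 equiv, present from the start), THF, −78 → 0 °C; concentrated, pentane, filtered under argon, used crude
Reagents that add atoms: chlorotrimethylsilane, C[Si](C)(C)Cl
Why: Kinetic γ-deprotonation of the 3-silyloxy enoate and O-silylation of the dienolate (second stage of the standard bis(silyl enol ether) preparation); the aryl ester is shielded by its two ortho substituents, the in situ quench at −78 °C outruns loss of aryloxide from the dienolate, and a small excess of base leaves the less acidic ring B methyl group untouched.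

Step 7
Reactants: 11 acetyl chloride; 12 1,1-dimethoxyethene
Product: 13 4,4-dimethoxybut-3-en-2-one
Conditions: 12 (2.1 equiv), Et2O, 0 → 20 °C; distillation
Reagents that add atoms: none
Why: C-acylation of a ketene acetal by an acid chloride followed by proton loss gives the push–pull enone, the second equivalent of ketene acetal taking up HCl as methyl acetate and chloromethane.

Step 8
Reactants: 10 benzyl 2,4-bis(benzyloxy)-5-{[(1E)-1,3-bis(trimethylsilyloxy)buta-1,3-dien-1-yl]oxy}-6-methylbenzoate; 13 4,4-dimethoxybut-3-en-2-one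
Product: 15 benzyl 2,4-bis(benzyloxy)-5-(2-hydroxy-4-methoxy-6-methylbenzoyloxy)-6-methylbenzoate, via open-chain methoxy dioxo octenoate ester 14 (not isolated)
Conditions: 13 (1.2 equiv), TiCl4 (1.2 equiv), 4 Å MS, CH2Cl2, −78 → 0 °C; then 1 M HCl
Reagents that add atoms: none
Why: TiCl4 binds the carbonyl oxygen of 13 and makes it a vinylogous dioxocarbenium ion with the positive charge on the dimethoxy carbon, so the terminal CH2 of diene 10 (future C3) adds there in a Mukaiyama–Michael step, and loss of one methoxide gives 14 (present as its titanium enolate) with the C3–C4 bond made and the surviving methoxy group on C4. The former ketene acetal carbon (future C1), now the central carbon of a β-keto ester enolate, adds to the methyl ketone (future C6) in a 6-(enolendo)-exo-trig aldol closure, and dehydration with enolisation aromatises ring A, leaving its C2 hydroxyl chelated to the ester. The closest known reaction is the TiCl4-mediated [3+3] cyclocondensation of 1-alkoxy-1,3-bis(silyloxy)buta-1,3-dienes with 3-alkoxy and 3,3-dialkoxy enones to give salicylates, the alkoxy group here being the ring B aryloxy group. No stereocentre is formed. The selectivity needed is orientational, terminal diene carbon to the dimethoxy carbon and not to the ketone (which would give the 2-hydroxy-6-methoxy-4-methyl isomer), and it is secured by the Lewis acid polarisation of 13 and by the higher nucleophilicity of the diene terminus over its internal carbon. One equivalent of TiCl4 and a ceiling of 0 °C are chosen to spare the benzyl ethers and the doubly ortho-substituted aryl ester.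

Step 9
Reactants: 15 benzyl 2,4-bis(benzyloxy)-5-(2-hydroxy-4-methoxy-6-methylbenzoyloxy)-6-methylbenzoate
Product: 17 benzyl 2,4-bis(benzyloxy)-3-formyl-5-(3-formyl-2-hydroxy-4-methoxy-6-methylbenzoyloxy)-6-methylbenzoate, via bis[chloro(methoxy)methyl] arene 16 (not isolated)
Conditions: Cl2CHOCH3 (5 equiv), TiCl4 (6 equiv), CH2Cl2, −78 → 0 °C; then ice-cold 1 M HCl
Reagents that add atoms: dichloromethyl methyl ether, COC(Cl)Cl; water, O
Why: Two-directional Rieche formylation (Friedel–Crafts alkylation by the titanium-activated α-chloro ether, hydrolysis on work-up); in ring A the titanium phenoxide at O-2 directs to its only free ortho carbon C3 in preference to C5, and in ring B only C3' is open and is activated by both flanking ether oxygens.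

Step 10
Reactants: 17 benzyl 2,4-bis(benzyloxy)-3-formyl-5-(3-formyl-2-hydroxy-4-methoxy-6-methylbenzoyloxy)-6-methylbenzoate
Product: 18 3-formyl-5-[(3-formyl-2-hydroxy-4-methoxy-6-methylbenzoyl)oxy]-2,4-dihydroxy-6-methylbenzoic acid
Conditions: H2 (1 atm), Pd/C (10% Pd on carbon), EtOAc, 20 °C, stopped after three equivalents of H2
Reagents that add atoms: none
Why: Catalytic hydrogenolysis of the benzyl ester and the two aryl benzyl ethers under neutral conditions should leave the depside ester, the methyl ether and the chelated aryl aldehydes intact.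

**Compound list**

1 | orsellinic acid (2,4-dihydroxy-6-methylbenzoic acid) | Cc1cc(O)cc(O)c1C(=O)O | starting material
2 | benzyl 2,4-dihydroxy-6-methylbenzoate | Cc1cc(O)cc(O)c1C(=O)OCc1ccccc1 | intermediate
3 | potassium salt of benzyl 2,4-dihydroxy-6-methyl-5-(sulfonatooxy)benzoate | Cc1c(OS(=O)(=O)[O-])c(O)cc(O)c1C(=O)OCc1ccccc1.[K+] | intermediate
4 | potassium salt of benzyl 2,4-bis(benzyloxy)-6-methyl-5-(sulfonatooxy)benzoate | Cc1c(OS(=O)(=O)[O-])c(OCc2ccccc2)cc(OCc2ccccc2)c1C(=O)OCc1ccccc1.[K+] | intermediate
5 | benzyl 2,4-bis(benzyloxy)-5-hydroxy-6-methylbenzoate | Cc1c(O)c(OCc2ccccc2)cc(OCc2ccccc2)c1C(=O)OCc1ccccc1 | intermediate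
6 | 2,2,6-trimethyl-4H-1,3-dioxin-4-one | CC1=CC(=O)OC(C)(C)O1 | starting material
7 | acetylketene (3-oxobut-1-en-1-one) | CC(=O)C=C=O | intermediate
8 | benzyl 2,4-bis(benzyloxy)-6-methyl-5-(3-oxobutanoyloxy)benzoate | CC(=O)CC(=O)Oc1c(C)c(C(=O)OCc2ccccc2)c(OCc2ccccc2)cc1OCc1ccccc1 | intermediate
9 | benzyl 2,4-bis(benzyloxy)-6-methyl-5-{[(2E)-3-(trimethylsilyloxy)but-2-enoyl]oxy}benzoate | C/C(O[Si](C)(C)C)=C\C(=O)Oc1c(C)c(C(=O)OCc2ccccc2)c(OCc2ccccc2)cc1OCc1ccccc1 | intermediate
10 | benzyl 2,4-bis(benzyloxy)-5-{[(1E)-1,3-bis(trimethylsilyloxy)buta-1,3-dien-1-yl]oxy}-6-methylbenzoate | C=C(O[Si](C)(C)C)/C=C(/O[Si](C)(C)C)Oc1c(C)c(C(=O)OCc2ccccc2)c(OCc2ccccc2)cc1OCc1ccccc1 | intermediate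
11 | acetyl chloride | CC(=O)Cl | starting material
12 | 1,1-dimethoxyethene | C=C(OC)OC | starting material
13 | 4,4-dimethoxybut-3-en-2-one | CC(=O)C=C(OC)OC | intermediate
14 | benzyl 2,4-bis(benzyloxy)-5-{[(5E)-5-methoxy-3,7-dioxooct-5-enoyl]oxy}-6-methylbenzoate (drawn in its neutral keto form) | CC(=O)/C=C(/OC)CC(=O)CC(=O)Oc1c(C)c(C(=O)OCc2ccccc2)c(OCc2ccccc2)cc1OCc1ccccc1 | intermediate
15 | benzyl 2,4-bis(benzyloxy)-5-(2-hydroxy-4-methoxy-6-methylbenzoyloxy)-6-methylbenzoate | COc1cc(C)c(C(=O)Oc2c(C)c(C(=O)OCc3ccccc3)c(OCc3ccccc3)cc2OCc2ccccc2)c(O)c1 | intermediate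
16 | benzyl 2,4-bis(benzyloxy)-3-[chloro(methoxy)methyl]-5-{3-[chloro(methoxy)methyl]-2-hydroxy-4-methoxy-6-methylbenzoyloxy}-6-methylbenzoate (both chloro ether carbons unassigned, mixture) | COc1cc(C)c(C(=O)Oc2c(C)c(C(=O)OCc3ccccc3)c(OCc3ccccc3)c(C(Cl)OC)c2OCc2ccccc2)c(O)c1C(Cl)OC | intermediate
17 | benzyl 2,4-bis(benzyloxy)-3-formyl-5-(3-formyl-2-hydroxy-4-methoxy-6-methylbenzoyloxy)-6-methylbenzoate | COc1cc(C)c(C(=O)Oc2c(C)c(C(=O)OCc3ccccc3)c(OCc3ccccc3)c(C=O)c2OCc2ccccc2)c(O)c1C=O | intermediate
18 | 3-formyl-5-[(3-formyl-2-hydroxy-4-methoxy-6-methylbenzoyl)oxy]-2,4-dihydroxy-6-methylbenzoic acid | COc1cc(C)c(C(=O)Oc2c(C)c(C(=O)O)c(O)c(C=O)c2O)c(O)c1C=O | target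

**Step count and risks**

Total steps: 10. Longest linear sequence: 9 (steps 1–6 and 8–10 from orsellinic acid); step 7 is a one-step side branch.

Steps most likely to fail:

1. Step 8 (key step). The risks are hydrolysis of the crude diene back to the acetoacetate before C–C bond formation, sluggish ring closure because the aryloxy ketene acetal carbon is a weaker nucleophile than its alkoxy counterpart, and chelation-assisted loss of the benzyl ether at O-2' under TiCl4. The same fallback serves if the diene of step 6 cannot be made cleanly. Fallback, setting out from 1 and 5 and coming back at 15: orsellinic acid 1 is methylated at the carboxyl group and at O-4 only (MeI, K2CO3, acetone, reflux; the chelated 2-hydroxyl stays free) to methyl 2-hydroxy-4-methoxy-6-methylbenzoate F1. This is saponified (KOH, aqueous DMSO, 80 °C, cold acidification) to 2-hydroxy-4-methoxy-6-methylbenzoic acid F2. With trifluoroacetic anhydride in toluene at 20 °C, F2 gives 2-hydroxy-4-methoxy-6-methylbenzoic trifluoroacetic anhydride F3, which acylates phenol 5 to 15. This replaces ring construction on the ester by formation of the depside ester bond from a finished ring A acid.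

2. Step 9. The risks are Lewis acid cleavage of benzyl ethers with C-benzylation of the electron-rich rings by the released benzyl cations, attack at C5 of ring A instead of C3, and an incomplete second formylation at the hindered C3'. Fallback, setting out from 15 and coming back at 18: MgBr2·OEt2 (toluene–Et2O, 70 °C) removes only the benzyl ether at O-2', which is chelated to the ester carbonyl, giving benzyl 4-benzyloxy-2-hydroxy-5-(2-hydroxy-4-methoxy-6-methylbenzoyloxy)-6-methylbenzoate F4. Each ring then has a free phenol with a single open ortho carbon, and magnesium-mediated ortho-formylation (MgCl2, Et3N, paraformaldehyde, MeCN, reflux) should give benzyl 4-benzyloxy-3-formyl-5-(3-formyl-2-hydroxy-4-methoxy-6-methylbenzoyloxy)-2-hydroxy-6-methylbenzoate F5. Hydrogenolysis (H2, Pd/C, EtOAc) then gives 18. Any material that loses the O-2' benzyl group in step 8 is F4 and can enter here.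

3. Step 2. The risks are low conversion, over-oxidation of the electron-rich phenolate to quinonoid and polymeric material, and loss of the water-soluble sulfate during isolation. Fallback, setting out from 2 and coming back at 5: NBS (MeCN, 0 °C) should brominate C5, para to O-2 and next to the methyl group, giving benzyl 5-bromo-2,4-dihydroxy-6-methylbenzoate F6. BnBr, K2CO3 and DMF give benzyl 2,4-bis(benzyloxy)-5-bromo-6-methylbenzoate F7. Miyaura borylation (bis(pinacolato)diboron, PdCl2(dppf), CH3CO2K, dioxane, 90 °C) gives benzyl 2,4-bis(benzyloxy)-6-methyl-5-(4,4,5,5-tetramethyl-1,3,2-dioxaborolan-2-yl)benzoate F8, and oxidation (H2O2, aqueous NaOH, THF, 0 °C) gives 5.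

**Further compounds**

F1 | step 8 | methyl 2-hydroxy-4-methoxy-6-methylbenzoate | COC(=O)c1c(C)cc(OC)cc1O
F2 | step 8 | 2-hydroxy-4-methoxy-6-methylbenzoic acid | COc1cc(C)c(C(=O)O)c(O)c1
F3 | step 8 | 2-hydroxy-4-methoxy-6-methylbenzoic trifluoroacetic anhydride | COc1cc(C)c(C(=O)OC(=O)C(F)(F)F)c(O)c1
F4 | step 9 | benzyl 4-benzyloxy-2-hydroxy-5-(2-hydroxy-4-methoxy-6-methylbenzoyloxy)-6-methylbenzoate | COc1cc(C)c(C(=O)Oc2c(C)c(C(=O)OCc3ccccc3)c(O)cc2OCc2ccccc2)c(O)c1
F5 | step 9 | benzyl 4-benzyloxy-3-formyl-5-(3-formyl-2-hydroxy-4-methoxy-6-methylbenzoyloxy)-2-hydroxy-6-methylbenzoate | COc1cc(C)c(C(=O)Oc2c(C)c(C(=O)OCc3ccccc3)c(O)c(C=O)c2OCc2ccccc2)c(O)c1C=O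
F6 | step 2 | benzyl 5-bromo-2,4-dihydroxy-6-methylbenzoate | Cc1c(Br)c(O)cc(O)c1C(=O)OCc1ccccc1
F7 | step 2 | benzyl 2,4-bis(benzyloxy)-5-bromo-6-methylbenzoate | Cc1c(Br)c(OCc2ccccc2)cc(OCc2ccccc2)c1C(=O)OCc1ccccc1
F8 | step 2 | benzyl 2,4-bis(benzyloxy)-6-methyl-5-(4,4,5,5-tetramethyl-1,3,2-dioxaborolan-2-yl)benzoate | Cc1c(B2OC(C)(C)C(C)(C)O2)c(OCc2ccccc2)cc(OCc2ccccc2)c1C(=O)OCc1ccccc1
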